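# Galbinic acid by pyrone–alkyne cycloaddition on the ring B ether oxygen

## Analysis of the target

Galbinic acid is a depsidone: rings A and B are joined by an ether oxygen and by an ester, which closes a seven-membered dibenzo[b,e][1,4]dioxepin-11-one, and ring B carries a fused five-membered hydroxy lactone (a 3-hydroxyphthalide). Ring A is labelled A1 (bears the lactone carbonyl), A2 (CH3), A3 (H), A4 (OH), A5 (CHO), A6 (ether oxygen); ring B is labelled B1 (CH2OAc), B2 (OH), B3 (phthalide carbonyl), B4 (lactol carbon), B5 (ether oxygen), B6 (ester oxygen). The only stereocentre is the lactol carbon on B4, which is (S). It is the cyclic hemiacetal of a 2-formylbenzoic acid, so it equilibrates with an achiral open form, and no second stereo element exists from which it could be relayed. The sensitive groups are the aryl ester of the seven-membered ring (nucleophiles), the benzylic acetate on B1 (it sits between two ring oxygens and is expelled as an ortho-quinone methide once a neighbouring phenol is deprotonated), the aldehyde and the lactol. The difficulty is the substitution density: ring B is hexasubstituted, ring A pentasubstituted. The strategy rests on the ether oxygen, which links A6 (between the A5 formyl carbon and the A1 carboxyl carbon) to B5 (between the B4 lactol carbon and the B6 ester oxygen). With four ortho substituents around it, this C–O–C unit is a poor goal for an aryl–oxygen coupling, so ring A is instead built on an oxygen that already sits on B5.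

## Retrosynthetic reasoning

**24 from 23.** The free lactol cannot carry its configuration through any step that opens it, so the last operation only removes three allyl carbonates from 23 under neutral conditions. The forward step must not pass through a free lactol oxygen anion.

**23 from 22.** The exocyclic O–C bond of the lactol carbonate is cut. Racemic 22 interconverts its enantiomers through the open formyl acid, so an enantioselective acyl transfer can funnel all of it into one configurationally stable carbonate. The stereocentre is therefore set at the very end, on the complete skeleton.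

**22 from 21.** Three O-methyl groups are removed in one operation: the aryl methyl ethers on A4 and B2 (each next to a carbonyl group) and the methyl acetal that masks the lactol. Methyl is chosen because the B2 oxygen must stay capped whenever base is present near the B1 acetoxymethyl group.

**21 from 20 and 19.** The ester C–O bond between the A1 carboxyl carbon and the B6 oxygen is cut. It is the most nucleophile-sensitive bond of the skeleton and is therefore formed late, by closing the seven-membered lactone of hydroxy acid 20. Acid 20 comes from 19 by acid cleavage of two 4-methoxybenzyl groups, so the B6 phenol appears under acid and never as a phenoxide beside the acetoxymethyl group. A silyl ether on B6 was avoided for two reasons: it would migrate to the neighbouring B5 phenoxide when the alkyne is attached, and its fluoride cleavage would trigger loss of acetate.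

**19 from 17 and 2 (key disconnection).** Two ring A bonds are cut: A1–A2 and A5–A6. This opens ring A into the two-carbon alkyne unit of 17, which already carries the B5 oxygen and the carboxyl carbon, and the four-carbon diene unit of pyrone 2, which carries CH3, H, OMe and CHO in their final order. The forward reaction is a (4+2) cycloaddition followed by decarboxylative cycloreversion. The hindered diaryl ether is thus never made by coupling; only a phenol–alkyne bond has to be made.

**17 from 16 and 5.** The O–C(sp) bond is cut. Phenol 16 is the complete ring B with one free hydroxyl (B5), and bromoalkyne 5 is an acceptor on which that phenoxide can substitute. The ring B aldehyde is masked as the cyclic methyl pseudo-ester so that it cannot react with the ynol ether.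

**16 from 14 and 13.** The B5 oxygen is traced back to a bromine atom (14), and the acetate to alcohol 13. The B6 oxygen is differentiated from B5 from the first step on, because B5 is not an oxygen until step 10.

**13 from 10.** The B3–B4 phthalide unit is cut at the bond between B4 and the lactol carbon. In 10 the only ring C–H lies between the ester and the bromine, so deprotonative metalation is unambiguous, and the neighbouring ester closes the phthalide.

**10 from 9, 8, 7 and 6.** The B1 carbon is cut off as a formyl group introduced between the two hydroxyls of 6, where the bromine blocks the alternative position. The two phenols are then capped differently (4-methoxybenzyl on B6, methyl on B2) and the aldehyde is reduced.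

**2 from 1; 5 from 4 and 3.** The diene is the formylated commercial pyrone. The dienophile carbon pair comes from propiolic acid as its 4-methoxybenzyl ester, so that the ring A ester and the B6 ether leave together in step 13.

## Alternatives that were turned down

**Alternative 1:** The disconnection is only the exocyclic O–acyl bond on the lactol carbon; the target is traced to the tris(allyl carbonate) A1 and this to racemic galbinic acid A2. In the forward key step a chiral acyl-transfer catalyst carbonates one lactol enantiomer of A2 while ring–chain tautomerism keeps the two enantiomers in equilibrium.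
- For it: it addresses the only stereocentre directly, uses the lability of the lactol as an asset, needs no chiral building block, and leaves a protecting group that is removed under neutral conditions.
- Against it: as a central strategy it makes no carbon–carbon bond and no carbocycle. The hexasubstituted ring B, the hindered ether and the seven-membered lactone all remain to be solved by some other plan for A2.
- Comparison: on stereocontrol it is as strong as the chosen plan, which in fact ends with this operation (A2 is 22, A1 is 23). What the chosen strategy adds is the construction of the skeleton.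

**Alternative 2:** Four carbon–carbon bonds of ring A and both ring closures are cut at once, back to A4, in which the B6 oxygen carries a 2-diazo-3-oxopentenoate and the B5 oxygen an alkynyl ether. Forward, light induces a Wolff rearrangement to an ester-substituted vinylketene, which adds (2+2) to the tethered ynol ether; four-electron ring opening and six-electron electrocyclization then give the protected depsidone A3.
- For it: two rings and four bonds form in one operation, no separate lactonization is needed, the tether fixes the regiochemistry, and the ring A phenol emerges free. On bonds per step and on step count after the key step it is stronger than the chosen cycloaddition.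
- Against it: A4 needs a diazo ester and an ynol ether on neighbouring oxygens of a fully substituted ring. The first bond must form inside a seven-membered ring that contains sp and sp2 centres. The ketene carries an α-ester, and such acylketenes usually react with electron-rich alkynes as oxadienes in a (4+2) mode to give pyranones. The carbene can also add to the alkyne before it rearranges.
- Comparison: the chosen key step is intermolecular and thermal, its precursor 17 has one sensitive function, and its regiochemistry follows a known polarity pattern. The price is two more steps afterwards (unmasking and lactonization).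

**Alternative 3:** Ring B is opened into the alkenyl diazo keto ester A6, which already carries ring A as an enol ether, and the siloxyalkyne A7. Forward, irradiation of A6 gives a vinylketene by Wolff rearrangement; cycloaddition with A7, ring opening and electrocyclization give the diaryl ether A5 with a free B6 phenol beside the ether oxygen.
- For it: all six ring B substituents are placed by the two components in one step, the ether oxygen is not made by aryl coupling, and the B6 hydroxyl is delivered free for lactonization. On the construction of ring B it is clearly stronger than the chosen route, which spends seven steps of aromatic chemistry there.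
- Against it: ring A must first be made as a pentasubstituted phenol and attached to a dicarbonyl fragment as an enol ether, so the hindered-oxygen problem returns in another form. The vinylketene again carries an α-ester and in addition a bulky acetal, and the electrocyclization must create six contiguous substituents. The silyl groups on B2 and on the B1 hydroxymethyl must later be exchanged. Two separate multistep arene syntheses are still needed.
- Comparison: the chosen strategy takes ring A from a commercial pyrone in one step and builds ring B by predictable, position-defined reactions, so the uncertainty is confined to one cycloaddition.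

Key step: step 12

Assumption: the lactol carbon racemizes through the open formyl acid under base; the (S)-lactol is assumed to keep its configuration in neutral or weakly acidic, non-nucleophilic media at or below room temperature.

Assumption: methyl 5-bromo-2,4-dihydroxybenzoate (6) is taken as a catalogue compound.

## Steps

Step 1
Reactants: 1 4-methoxy-6-methyl-2H-pyran-2-one
Product: 2 4-methoxy-6-methyl-2-oxo-2H-pyran-3-carbaldehyde (3-formyl-4-methoxy-6-methyl-2-pyrone)
Conditions: Cl2CHOMe, TiCl4, CH2Cl2, −10 → 0 °C; then ice-water
Reagents that add atoms: dichloromethyl methyl ether COC(Cl)Cl; water O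
Why: Rieche formylation at C3, the enol-ether β-carbon between the lactone carbonyl and the methoxy group and the most nucleophilic ring position; hydrolysis of the chloro(methoxy)methyl intermediate releases the aldehyde. Formylation of 4-methoxy-6-alkyl-2-pyrones at C3 in this way is established.

Step 2
Reactants: 3 propiolic acid
Product: 4 4-methoxybenzyl propiolate
Conditions: 4-MeOC6H4CH2Cl, K2CO3, DMF, 0 °C → rt
Reagents that add atoms: 4-methoxybenzyl chloride COc1ccc(CCl)cc1
Why: O-alkylation of the carboxylate (SN2 at the benzylic chloride); the weak base and low temperature should keep conjugate addition to the ynoate in check.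

Step 3
Reactants: 4 4-methoxybenzyl propiolate
Product: 5 4-methoxybenzyl 3-bromopropiolate
Conditions: NBS, AgNO3 (10 mol%), acetone, rt, dark
Reagents that add atoms: N-bromosuccinimide O=C1CCC(=O)N1Br
Why: Silver-catalysed electrophilic bromination of the terminal alkyne through the silver acetylide, the standard route to 3-bromopropiolate esters.

Step 4
Reactants: 6 methyl 5-bromo-2,4-dihydroxybenzoate
Product: 7 methyl 5-bromo-3-formyl-2,4-dihydroxybenzoate
Conditions: (CH2)6N4, CF3CO2H, 80 °C; then 3 M aq. HCl, 60 °C
Reagents that add atoms: hexamethylenetetramine C1N2CN3CN1CN(C2)C3; water O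
Why: Duff formylation; C3 (future B1) is the only free position ortho to a hydroxyl, because C5 is blocked by bromine and C6 is meta to both hydroxyls, so the formyl group should enter between the two phenols. The bromine later becomes the B5 oxygen.

Step 5
Reactants: 7 methyl 5-bromo-3-formyl-2,4-dihydroxybenzoate
Product: 8 methyl 5-bromo-3-formyl-2-hydroxy-4-[(4-methoxybenzyl)oxy]benzoate
Conditions: 4-MeOC6H4CH2Cl (1.05 equiv), K2CO3 (1.0 equiv), DMF, rt
Reagents that add atoms: 4-methoxybenzyl chloride COc1ccc(CCl)cc1
Why: Williamson etherification; the 4-hydroxyl (para to the ester, future B6 oxygen) is the more acidic phenol and should react first, while the 2-hydroxyl, held between the aldehyde and the ester carbonyl by hydrogen bonding, should stay free, which is the usual selectivity of 3-formyl-2,4-dihydroxybenzoates.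

Step 6
Reactants: 8 methyl 5-bromo-3-formyl-2-hydroxy-4-[(4-methoxybenzyl)oxy]benzoate
Product: 9 methyl 5-bromo-3-formyl-2-methoxy-4-[(4-methoxybenzyl)oxy]benzoate
Conditions: MeI, K2CO3, DMF, 45 °C
Reagents that add atoms: iodomethane CI
Why: Williamson methylation of the chelated phenol under forcing conditions; the methyl ether keeps the B2 oxygen capped in every later step in which base meets the acetoxymethyl group.

Step 7
Reactants: 9 methyl 5-bromo-3-formyl-2-methoxy-4-[(4-methoxybenzyl)oxy]benzoate
Product: 10 methyl 5-bromo-3-(hydroxymethyl)-2-methoxy-4-[(4-methoxybenzyl)oxy]benzoate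
Conditions: NaBH4, THF/MeOH, 0 °C
Reagents that add atoms: none
Why: Hydride reduction, chemoselective for the aldehyde over the methyl ester and the aryl bromide.

Step 8
Reactants: 10 methyl 5-bromo-3-(hydroxymethyl)-2-methoxy-4-[(4-methoxybenzyl)oxy]benzoate
Product: 13 racemic 4-bromo-6-(hydroxymethyl)-3,7-dimethoxy-5-[(4-methoxybenzyl)oxy]isobenzofuran-1(3H)-one, via arylmagnesium chloride 11 (not isolated), via lactol 12 (not isolated)
Conditions: TMPMgCl·LiCl (2.3 equiv), THF, −20 °C; DMF, −20 °C → rt; 1 M aq. citric acid; then MeOH, PPTS (cat.), 50 °C
Reagents that add atoms: N,N-dimethylformamide CN(C)C=O; methanol CO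
Why: Directed ortho-magnesiation: after the alcohol is deprotonated, the hindered amide base removes the only ring hydrogen, which lies between the ester and the bromine (future B4), and the arylmagnesium is formylated by DMF. The tetrahedral alkoxide should lactonize onto the neighbouring methyl ester, acid work-up gives the lactol, and acetal exchange in methanol gives the methyl pseudo-ester; an uncyclized formyl ester would converge on the same product in the methanol step. The new acetal carbon is racemic and is the future lactol carbon, set in step 16.

Step 9
Reactants: 13 racemic 4-bromo-6-(hydroxymethyl)-3,7-dimethoxy-5-[(4-methoxybenzyl)oxy]isobenzofuran-1(3H)-one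
Product: 14 racemic {4-bromo-3,7-dimethoxy-5-[(4-methoxybenzyl)oxy]-1-oxo-1,3-dihydroisobenzofuran-6-yl}methyl acetate
Conditions: Ac2O, pyridine, DMAP (cat.), CH2Cl2, 0 °C
Reagents that add atoms: acetic anhydride CC(=O)OC(C)=O
Why: Acylation of the primary benzylic alcohol under nucleophilic catalysis; no organometallic or hydride reagent is used after this point.

Step 10
Reactants: 14 racemic {4-bromo-3,7-dimethoxy-5-[(4-methoxybenzyl)oxy]-1-oxo-1,3-dihydroisobenzofuran-6-yl}methyl acetate
Product: 16 racemic {4-hydroxy-3,7-dimethoxy-5-[(4-methoxybenzyl)oxy]-1-oxo-1,3-dihydroisobenzofuran-6-yl}methyl acetate (ring B phenol), via pinacol boronate 15 (not isolated)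
Conditions: B2pin2, Pd(OAc)2 (5 mol%), SPhos (10 mol%), KOAc, 1,4-dioxane, 80 °C; then H2O2 (30% aq.), NaHCO3, THF, 0 °C
Reagents that add atoms: hydrogen peroxide OO; bis(pinacolato)diboron CC1(C)OB(OC1(C)C)B1OC(C)(C)C(C)(C)O1 (boron of 15 only)
Why: Miyaura borylation (oxidative addition of zerovalent palladium into the C–Br bond, transmetalation with the diboron) followed by oxidative aryl migration from boron to oxygen turns the bromine into the B5 hydroxyl at the same carbon. A biaryl phosphine catalyst is chosen because it should not ionize the benzylic acetate, and the phenoxide formed is meta to the acetoxymethyl group, so no quinone methide can arise.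

Step 11
Reactants: 16 racemic {4-hydroxy-3,7-dimethoxy-5-[(4-methoxybenzyl)oxy]-1-oxo-1,3-dihydroisobenzofuran-6-yl}methyl acetate; 5 4-methoxybenzyl 3-bromopropiolate
Product: 17 racemic 4-methoxybenzyl 3-({6-(acetoxymethyl)-3,7-dimethoxy-5-[(4-methoxybenzyl)oxy]-1-oxo-1,3-dihydroisobenzofuran-4-yl}oxy)propiolate (ring B aryl ynol ether)
Conditions: Cs2CO3 (1.1 equiv), DMF, −40 °C; phenoxide added slowly to 5 (1.5 equiv), −40 → 0 °C
Reagents that add atoms: none
Why: Nucleophilic substitution at acetylenic carbon by addition–elimination: the phenoxide adds to the bromine-bearing carbon of the ynoate and the ester-stabilized vinyl anion expels bromide. Inverse addition without free phenol should suppress protonation of that anion and a second addition to the product.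

Step 12
Reactants: 17 racemic 4-methoxybenzyl 3-({6-(acetoxymethyl)-3,7-dimethoxy-5-[(4-methoxybenzyl)oxy]-1-oxo-1,3-dihydroisobenzofuran-4-yl}oxy)propiolate; 2 4-methoxy-6-methyl-2-oxo-2H-pyran-3-carbaldehyde
Product: 19 racemic 4-methoxybenzyl 2-({6-(acetoxymethyl)-3,7-dimethoxy-5-[(4-methoxybenzyl)oxy]-1-oxo-1,3-dihydroisobenzofuran-4-yl}oxy)-3-formyl-4-methoxy-6-methylbenzoate (seco ester), via bicyclic lactone 18 (not isolated)
Conditions: 2 (3 equiv), BHT (cat.), toluene, 125 °C, sealed tube
Reagents that add atoms: none
Why: The aryloxy group makes the ester-bearing alkyne carbon nucleophilic, and the formyl and lactone carbonyls make the methyl-bearing pyrone carbon C6 electrophilic, so an asynchronous (4+2) addition across C3 and C6 should form the A1–A2 bond first and the A5–A6 bond second. The resulting 2-oxabicyclo[2.2.2]octadienone 18 loses carbon dioxide by retro-(4+2) reaction at the reaction temperature and leaves the aromatic ring A. The closest known reaction type is the thermal Diels–Alder/decarboxylation sequence of 3-acyl-2-pyrones with alkynes, ynamines and ketene acetals, in which the donor-bearing carbon of the dienophile ends up next to the 3-acyl group, as required here. Ring A closes by intermolecular (4+2) cycloaddition (two σ bonds, six-membered carbocycle) and is aromatized by the cycloreversion; no ring is closed onto a chain. No lasting stereocentre is formed, because the two bridgeheads of 18 become aromatic carbons, and the acetal centre of ring B is untouched. The step needs regioselectivity (oxygen-bearing alkyne carbon to the formyl-bearing C3), which the matched polarization of both partners should secure, and chemoselectivity for the carbocyclic diene over the formyl-containing oxadiene, which is favoured because the methoxy group deactivates and shields C4 and because only the C3/C6 mode ends in irreversible loss of gas. In 17 both positions ortho to the ether oxygen are substituted, no free hydroxyl is present, and the ring B aldehyde is masked as the pseudo-ester, so neither a sigmatropic shift nor a carbonyl–alkyne reaction should compete. The pyrone delivers CH3, H, OMe and CHO in their final order, and the alkyne delivers the carboxyl carbon and the ether oxygen already bonded to B5.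

Step 13
Reactants: 19 racemic 4-methoxybenzyl 2-({6-(acetoxymethyl)-3,7-dimethoxy-5-[(4-methoxybenzyl)oxy]-1-oxo-1,3-dihydroisobenzofuran-4-yl}oxy)-3-formyl-4-methoxy-6-methylbenzoate
Product: 20 racemic 2-{[6-(acetoxymethyl)-5-hydroxy-3,7-dimethoxy-1-oxo-1,3-dihydroisobenzofuran-4-yl]oxy}-3-formyl-4-methoxy-6-methylbenzoic acid (seco hydroxy acid)
Conditions: CF3CO2H/CH2Cl2 (1:9), pentamethylbenzene (10 equiv), 0 °C
Reagents that add atoms: none
Why: Acidolysis of the 4-methoxybenzyl ether and ester through the 4-methoxybenzyl cation, which is trapped by Friedel–Crafts alkylation of pentamethylbenzene; the acyl acetal and the acetate should ionize much more slowly. The B6 phenol is released under acid and therefore never exists as a phenoxide beside the acetoxymethyl group.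

Step 14
Reactants: 20 racemic 2-{[6-(acetoxymethyl)-5-hydroxy-3,7-dimethoxy-1-oxo-1,3-dihydroisobenzofuran-4-yl]oxy}-3-formyl-4-methoxy-6-methylbenzoic acid
Product: 21 racemic tri-O-methylgalbinic acid (methyl ethers on the A4 and B2 oxygens plus methyl acetal on the lactol oxygen)
Conditions: DCC (1.5 equiv), CH2Cl2 (0.005 M), 0 °C → rt
Reagents that add atoms: none
Why: Carbodiimide lactonization without added base: the O-acylisourea of the A1 carboxyl group is captured by the B6 phenol to close the seven-membered dioxepinone, the customary closure of 2-(2-hydroxyaryloxy)benzoic acids to depsidones; high dilution favours ring closure over oligomer formation.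

Step 15
Reactants: 21 racemic tri-O-methylgalbinic acid
Product: 22 racemic galbinic acid
Conditions: BCl3 (8 equiv), CH2Cl2, −78 → −10 °C; then THF/H2O, 0 °C → rt
Reagents that add atoms: water O (lactol hydroxyl oxygen when the acetal carbon passes through its chloride)
Why: Chelation-assisted Lewis acid dealkylation: boron trichloride cleaves the two aryl methyl ethers that lie next to a carbonyl group and converts the methyl acetal into the chloride, which hydrolyses to the lactol on work-up. The aryl ester and the diaryl ether are not expected to react at this temperature; the lactol is obtained as the racemate.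

Step 16
Reactants: 22 racemic galbinic acid
Product: 23 galbinic acid tris(allyl carbonate), lactol carbon with the spatial arrangement of the target (R descriptor because the carbonate oxygen outranks the ring oxygen)
Conditions: (CH2=CHCH2OCO)2O (4.5 equiv), (2S,3R)-HyperBTM (10 mol%), i-Pr2NEt (4 equiv), CH2Cl2, −40 °C
Reagents that add atoms: diallyl dicarbonate C=CCOC(=O)OC(=O)OCC=C
Why: Proposed new method: the isothiourea is acylated by the dicarbonate to an N-allyloxycarbonyl isothiouronium ion that should carbonate one lactol enantiomer faster, while base-mediated ring–chain tautomerism through the achiral formyl carboxylate keeps the two enantiomers in equilibrium, so the catalyst alone fixes the configuration (the catalyst enantiomer is chosen for the required sense); the closest known reaction type is the acylative dynamic kinetic resolution of 3-hydroxyphthalides with carboxylic anhydrides under chiral isothiourea or related acyl-transfer catalysis, and dicarbonates are known acyl donors for isothioureas in carboxyl-transfer reactions. The two phenols are carbonated without selectivity, which is harmless and removes the free phenol beside the acetoxymethyl group.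

Step 17
Reactants: 23 galbinic acid tris(allyl carbonate)
Product: 24 galbinic acid, (S) at the lactol carbon
Conditions: Pd(PPh3)4 (5 mol%), PhNHMe (10 equiv), THF, 0 °C; pH 5 buffer work-up
Reagents that add atoms: none
Why: Tsuji–Trost deallylation: zerovalent palladium ionizes the allyl carbonates, N-methylaniline takes up the allyl groups, and the resulting anilinium ion protonates the carbonic half esters, which lose carbon dioxide without leaving a free lactol oxygen anion, so the configuration from step 16 should be kept. The amine is too weak a base to open the lactol or to deprotonate the phenols to any extent.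

## Compound list

1 | 4-methoxy-6-methyl-2H-pyran-2-one | Cc1cc(OC)cc(=O)o1 | starting material
2 | 4-methoxy-6-methyl-2-oxo-2H-pyran-3-carbaldehyde | Cc1cc(OC)c(C=O)c(=O)o1 | intermediate
3 | propiolic acid | C#CC(=O)O | starting material
4 | 4-methoxybenzyl propiolate | C#CC(=O)OCc1ccc(OC)cc1 | intermediate
5 | 4-methoxybenzyl 3-bromopropiolate | BrC#CC(=O)OCc1ccc(OC)cc1 | intermediate
6 | methyl 5-bromo-2,4-dihydroxybenzoate | COC(=O)c1cc(Br)c(O)cc1O | starting material
7 | methyl 5-bromo-3-formyl-2,4-dihydroxybenzoate | COC(=O)c1cc(Br)c(O)c(C=O)c1O | intermediate
8 | methyl 5-bromo-3-formyl-2-hydroxy-4-[(4-methoxybenzyl)oxy]benzoate | COC(=O)c1cc(Br)c(OCc2ccc(OC)cc2)c(C=O)c1O | intermediate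
9 | methyl 5-bromo-3-formyl-2-methoxy-4-[(4-methoxybenzyl)oxy]benzoate | COC(=O)c1cc(Br)c(OCc2ccc(OC)cc2)c(C=O)c1OC | intermediate
10 | methyl 5-bromo-3-(hydroxymethyl)-2-methoxy-4-[(4-methoxybenzyl)oxy]benzoate | COC(=O)c1cc(Br)c(OCc2ccc(OC)cc2)c(CO)c1OC | intermediate
11 | arylmagnesium chloride of 10 (MgCl on the carbon between ester and bromine, chloromagnesium alkoxide on the hydroxymethyl group) | COC(=O)c1c([Mg]Cl)c(Br)c(OCc2ccc(OC)cc2)c(CO[Mg]Cl)c1OC | intermediate
12 | racemic 4-bromo-3-hydroxy-6-(hydroxymethyl)-7-methoxy-5-[(4-methoxybenzyl)oxy]isobenzofuran-1(3H)-one (lactol) | OC1OC(=O)c2c(OC)c(CO)c(OCc3ccc(OC)cc3)c(Br)c12 | intermediate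
13 | racemic 4-bromo-6-(hydroxymethyl)-3,7-dimethoxy-5-[(4-methoxybenzyl)oxy]isobenzofuran-1(3H)-one | COC1OC(=O)c2c(OC)c(CO)c(OCc3ccc(OC)cc3)c(Br)c12 | intermediate
14 | racemic {4-bromo-3,7-dimethoxy-5-[(4-methoxybenzyl)oxy]-1-oxo-1,3-dihydroisobenzofuran-6-yl}methyl acetate | COC1OC(=O)c2c(OC)c(COC(C)=O)c(OCc3ccc(OC)cc3)c(Br)c12 | intermediate
15 | pinacol boronate of 14 (boronate in place of bromine) | COC1OC(=O)c2c(OC)c(COC(C)=O)c(OCc3ccc(OC)cc3)c(B3OC(C)(C)C(C)(C)O3)c12 | intermediate
16 | racemic {4-hydroxy-3,7-dimethoxy-5-[(4-methoxybenzyl)oxy]-1-oxo-1,3-dihydroisobenzofuran-6-yl}methyl acetate (ring B phenol) | COC1OC(=O)c2c(OC)c(COC(C)=O)c(OCc3ccc(OC)cc3)c(O)c12 | intermediate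
17 | racemic 4-methoxybenzyl 3-({6-(acetoxymethyl)-3,7-dimethoxy-5-[(4-methoxybenzyl)oxy]-1-oxo-1,3-dihydroisobenzofuran-4-yl}oxy)propiolate (ring B aryl ynol ether) | COC1OC(=O)c2c(OC)c(COC(C)=O)c(OCc3ccc(OC)cc3)c(OC#CC(=O)OCc3ccc(OC)cc3)c12 | intermediate
18 | bicyclic lactone (2-oxabicyclo[2.2.2]octa-5,7-dien-3-one) from 17 and 2, mixture of diastereomers | COC1OC(=O)c2c(OC)c(COC(C)=O)c(OCc3ccc(OC)cc3)c(OC3=C(C(=O)OCc4ccc(OC)cc4)C4(C)OC(=O)C3(C=O)C(OC)=C4)c12 | intermediate
19 | racemic 4-methoxybenzyl 2-({6-(acetoxymethyl)-3,7-dimethoxy-5-[(4-methoxybenzyl)oxy]-1-oxo-1,3-dihydroisobenzofuran-4-yl}oxy)-3-formyl-4-methoxy-6-methylbenzoate (seco ester) | COC1OC(=O)c2c(OC)c(COC(C)=O)c(OCc3ccc(OC)cc3)c(Oc3c(C=O)c(OC)cc(C)c3C(=O)OCc3ccc(OC)cc3)c12 | intermediate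
20 | racemic 2-{[6-(acetoxymethyl)-5-hydroxy-3,7-dimethoxy-1-oxo-1,3-dihydroisobenzofuran-4-yl]oxy}-3-formyl-4-methoxy-6-methylbenzoic acid | COC1OC(=O)c2c(OC)c(COC(C)=O)c(O)c(Oc3c(C=O)c(OC)cc(C)c3C(=O)O)c12 | intermediate
21 | racemic tri-O-methylgalbinic acid (methyl on the A4 oxygen, on the B2 oxygen and on the lactol oxygen) | COC1OC(=O)c2c(OC)c(COC(C)=O)c3OC(=O)c4c(C)cc(OC)c(C=O)c4Oc3c12 | intermediate
22 | racemic galbinic acid | CC(=O)OCc1c(O)c2c(c3c1OC(=O)c1c(C)cc(O)c(C=O)c1O3)C(O)OC2=O | intermediate
23 | galbinic acid tris(allyl carbonate), single lactol configuration | CC(=O)OCc1c(OC(=O)OCC=C)c2c(c3c1OC(=O)c1c(C)cc(OC(=O)OCC=C)c(C=O)c1O3)[C@@H](OC(=O)OCC=C)OC2=O | intermediate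
24 | galbinic acid, (S) at the lactol carbon | CC(=O)OCc1c(O)c2c(c3c1OC(=O)c1c(C)cc(O)c(C=O)c1O3)[C@@H](O)OC2=O | target

## Step count and least certain steps

Total step count: 17. Longest linear sequence: 14 steps (steps 4 to 17, from 6 to 24).

**Step 16 (the step labelled as a proposed new method).** The carbonate transfer may show poor discrimination between the lactol enantiomers, or acylation may outrun lactol equilibration, because an N-alkoxycarbonyl isothiouronium ion is a less studied acylating species than the N-acyl ions of the known resolutions. Fallback with known chemistry, from 22 back to 23: 22 is carbonated without selectivity (allyl chloroformate, pyridine, CH2Cl2, 0 °C) to the racemic tris(allyl carbonate) F1, which is configurationally stable and is separated by preparative chromatography on a chiral stationary phase into 23 and the enantiomer of 23 F2. F2 can be returned to racemic 22 under the conditions of step 17 followed by a trace of base and used again.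

**Step 12 (key step).** The cycloaddition may be too slow, because the alkyne is a push–pull system and the pyrone is deactivated by its methoxy group, so that thermal decay of the ynol ether or addition in the oxadiene mode takes over. Fallback that changes the approach, from 16 back to 19: the phenoxide of 16 (Cs2CO3, DMSO, 70 °C) displaces fluoride from 4-methoxybenzyl 2-fluoro-3-formyl-4-methoxy-6-methylbenzoate F3 by nucleophilic aromatic substitution, the fluorine being activated by the ortho formyl and ortho ester groups. F3 would be prepared separately in about four steps by fluorine-directed ortho-lithiation chemistry from a commercial fluoroanisole.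

**Step 11.** The vinyl anion may be protonated before it expels bromide, and a second phenoxide may then add to give a ketene acetal. Fallback, from 16 and 4 back to 17: conjugate addition of 16 to 4 (DABCO cat., CH2Cl2) gives the (E)-3-aryloxyacrylate F4; bromine addition and loss of hydrogen bromide (Br2, CH2Cl2, −78 °C; then Et3N) give the 2-bromo-3-aryloxyacrylate F5 (alkene geometry not fixed); dehydrobromination with KN(SiMe3)2 in THF at −78 °C gives 17.

**Step 15.** The benzylic acetate may ionize next to the boron-bound B2 oxygen and be exchanged for chloride. Fallback, from 21 back to 22: the exchange is driven to completion with excess BCl3 at 0 °C to give the chloromethyl analogue of 22 F6, and the acetate is put back by silver-assisted substitution (AgOAc, AcOH, rt).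

**Step 17.** Configuration may be lost if the carbonic half ester of the lactol decarboxylates to the free oxygen anion, which opens to the achiral formyl carboxylate. Fallback, from 22 back to 24: the resolution of step 16 is run with 2,2,2-trichloroethyl chloroformate in place of the dicarbonate to give the tris(2,2,2-trichloroethyl carbonate) F7, and the carbonates are removed reductively in an acidic medium (Zn, AcOH/THF, 0 °C), where the half ester is protonated at all times.

## Further compounds

F1 | step 16 | racemic galbinic acid tris(allyl carbonate) | CC(=O)OCc1c(OC(=O)OCC=C)c2c(c3c1OC(=O)c1c(C)cc(OC(=O)OCC=C)c(C=O)c1O3)C(OC(=O)OCC=C)OC2=O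
F2 | step 16 | enantiomer of 23 | CC(=O)OCc1c(OC(=O)OCC=C)c2c(c3c1OC(=O)c1c(C)cc(OC(=O)OCC=C)c(C=O)c1O3)[C@H](OC(=O)OCC=C)OC2=O
F3 | step 12 | 4-methoxybenzyl 2-fluoro-3-formyl-4-methoxy-6-methylbenzoate | COc1ccc(COC(=O)c2c(C)cc(OC)c(C=O)c2F)cc1
F4 | step 11 | racemic 4-methoxybenzyl (E)-3-({6-(acetoxymethyl)-3,7-dimethoxy-5-[(4-methoxybenzyl)oxy]-1-oxo-1,3-dihydroisobenzofuran-4-yl}oxy)acrylate | COC1OC(=O)c2c(OC)c(COC(C)=O)c(OCc3ccc(OC)cc3)c(O/C=C/C(=O)OCc3ccc(OC)cc3)c12
F5 | step 11 | racemic 4-methoxybenzyl 2-bromo-3-({6-(acetoxymethyl)-3,7-dimethoxy-5-[(4-methoxybenzyl)oxy]-1-oxo-1,3-dihydroisobenzofuran-4-yl}oxy)acrylate, alkene geometry not fixed | COC1OC(=O)c2c(OC)c(COC(C)=O)c(OCc3ccc(OC)cc3)c(OC=C(Br)C(=O)OCc3ccc(OC)cc3)c12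
F6 | step 15 | racemic chloromethyl analogue of galbinic acid (CH2Cl in place of CH2OAc on B1) | ClCc1c(O)c2c(c3c1OC(=O)c1c(C)cc(O)c(C=O)c1O3)C(O)OC2=O
F7 | step 17 | galbinic acid tris(2,2,2-trichloroethyl carbonate), single lactol configuration | CC(=O)OCc1c(OC(=O)OCC(Cl)(Cl)Cl)c2c(c3c1OC(=O)c1c(C)cc(OC(=O)OCC(Cl)(Cl)Cl)c(C=O)c1O3)[C@@H](OC(=O)OCC(Cl)(Cl)Cl)OC2=O
A1 | alternative 1 | galbinic acid tris(allyl carbonate), single lactol configuration (identical with 23) | CC(=O)OCc1c(OC(=O)OCC=C)c2c(c3c1OC(=O)c1c(C)cc(OC(=O)OCC=C)c(C=O)c1O3)[C@@H](OC(=O)OCC=C)OC2=O
A2 | alternative 1 | racemic galbinic acid (identical with 22) | CC(=O)OCc1c(O)c2c(c3c1OC(=O)c1c(C)cc(O)c(C=O)c1O3)C(O)OC2=O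
A3 | alternative 2 | protected depsidone with complete rings A and B | CC(=O)OCc1c(OCOC)c(C(=O)OC(C)(C)C)c(C(OC)OC)c3c1OC(=O)c1c(C)cc(O)c(C(OCC)OCC)c1O3
A4 | alternative 2 | ring B aryl 2-diazo-4-methyl-3-oxopent-4-enoate carrying a 3,3-diethoxyprop-1-ynyl ether on the neighbouring oxygen | CC(=O)OCc1c(OCOC)c(C(=O)OC(C)(C)C)c(C(OC)OC)c(OC#CC(OCC)OCC)c1OC(=O)C(=[N+]=[N-])C(=O)C(C)=C
A5 | alternative 3 | diaryl ether with complete ring B and a free phenol beside the ether oxygen | C=CCOC(=O)c1c(C)cc(OCOC)c(C(OC)OC)c1Oc1c(C(OC)OC)c(C(=O)OC(C)(C)C)c(O[Si](C(C)C)(C(C)C)C(C)C)c(CO[Si](C)(C)C(C)(C)C)c1O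
A6 | alternative 3 | tert-butyl 5-aryloxy-2-diazo-4-(dimethoxymethyl)-3-oxopent-4-enoate with ring A as the aryl group | C=CCOC(=O)c1c(C)cc(OCOC)c(C(OC)OC)c1OC=C(C(OC)OC)C(=O)C(=[N+]=[N-])C(=O)OC(C)(C)C
A7 | alternative 3 | 3-(tert-butyldimethylsilyloxy)prop-1-ynyl triisopropylsilyl ether (siloxyalkyne) | CC(C)[Si](OC#CCO[Si](C)(C)C(C)(C)C)(C(C)C)C(C)C
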